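## Plan

1. Retrosynthesis: cut the C8–prenyl bond first (back to the 5-O-prenyl ether, para-Claisen–Cope), then C3–C4 of ring C (back to an achiral aldehyde), then the C2=C3 methylene (back to an aryl 4-methoxybenzoate), then the O1–C and O5–C bonds (back to 2,6-dihydroxy-4-methoxybenzaldehyde).
2. Enabling feature: C4 is a carbonyl carbon on C4a of ring A, ortho to O1, and C2 carries only H, O1 and the anisyl ring. The enol ether O1–C2(anisyl)=C3H2 plus a C4–H aldehyde is therefore an isomer of the flavanone, and adding C4–H across C2=C3 (C4 to C3, H to C2) gives ring C and the stereocentre with no by-product.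
3. Forward: rings A and B are bought. O5 is prenylated, O1 aroylated, the aldehyde masked as an acetal, the ester methylenated and the aldehyde unmasked; then ring C is closed, and last the prenyl group is moved from O5 to C8.
4. Stereochemistry: the only stereocentre, C2 (S), comes from catalyst-controlled hydride delivery (chiral bisphosphine on rhodium) during ring closure; no basic step follows.
5. Helpers: the dimethyl acetal is a temporary aldehyde mask (removed in step 5); the O5-prenyl group protects the peri-hydroxyl in the key step and then becomes the C8 substituent.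

Key step: step 6

Remark 1: 2,6-dihydroxy-4-methoxybenzaldehyde (1) is taken as a catalogue compound; otherwise one selective 4-O-methylation of 2,4,6-trihydroxybenzaldehyde would supply it.
Remark 2: the facial sense of the bisphosphine cannot be assigned in advance for this substrate class; the ligand enantiomer that furnishes the (2S) flavanone is the one to be used.

## Route

Step 1
Reactants: 1 2,6-dihydroxy-4-methoxybenzaldehyde; 2 prenyl bromide (1-bromo-3-methylbut-2-ene)
Product: 3 2-hydroxy-4-methoxy-6-[(3-methylbut-2-en-1-yl)oxy]benzaldehyde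
Conditions: 2 (1.0 equiv), K2CO3 (1.1 equiv), acetone, rt
Reagents that add atoms: prenyl bromide 2, CC(C)=CCBr
Why: Williamson etherification of the symmetric bis-phenol should stop at the mono-ether, because the remaining hydroxyl is then locked in a hydrogen bond to the formyl oxygen and is much less nucleophilic.

Step 2
Reactants: 3 2-hydroxy-4-methoxy-6-[(3-methylbut-2-en-1-yl)oxy]benzaldehyde; 4 4-methoxybenzoyl chloride
Product: 5 2-formyl-5-methoxy-3-[(3-methylbut-2-en-1-yl)oxy]phenyl 4-methoxybenzoate
Conditions: 4 (1.2 equiv), Et3N, DMAP (cat.), CH2Cl2, 0 °C to rt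
Reagents that add atoms: 4-methoxybenzoyl chloride 4, COc1ccc(C(=O)Cl)cc1
Why: DMAP-catalysed O-acylation of a phenol by an aroyl chloride is reliable even for hydrogen-bonded ortho-formyl phenols and places the future C2 and ring B on O1.

Step 3
Reactants: 5 2-formyl-5-methoxy-3-[(3-methylbut-2-en-1-yl)oxy]phenyl 4-methoxybenzoate
Product: 6 2-(dimethoxymethyl)-5-methoxy-3-[(3-methylbut-2-en-1-yl)oxy]phenyl 4-methoxybenzoate
Conditions: HC(OMe)3 (10 equiv), camphorsulfonic acid (2 mol %), CH2Cl2, rt; Et3N quench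
Reagents that add atoms: trimethyl orthoformate, COC(OC)OC
Why: acid-catalysed acetalisation driven by loss of methyl formate masks the aldehyde, which would otherwise be methylenated before the ester in step 4, and the aprotic medium avoids methanolysis of the aryl ester.

Step 4
Reactants: 6 2-(dimethoxymethyl)-5-methoxy-3-[(3-methylbut-2-en-1-yl)oxy]phenyl 4-methoxybenzoate
Product: 7 2-(dimethoxymethyl)-5-methoxy-1-{[1-(4-methoxyphenyl)ethenyl]oxy}-3-[(3-methylbut-2-en-1-yl)oxy]benzene
Conditions: Cp2TiMe2 (2.5 equiv), toluene, 70 °C, dark; filtration through basic Al2O3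
Reagents that add atoms: dimethyltitanocene Cp2TiMe2, C[Ti](C)(C1C=CC=C1)C1C=CC=C1
Why: Petasis methylenation turns an aryl ester into an aryl 1-arylvinyl ether through the titanocene methylidene and an oxatitanacyclobutane, and its neutral conditions should leave the acetal, the prenyl ether and the methyl ethers untouched.

Step 5
Reactants: 7 2-(dimethoxymethyl)-5-methoxy-1-{[1-(4-methoxyphenyl)ethenyl]oxy}-3-[(3-methylbut-2-en-1-yl)oxy]benzene
Product: 8 4-methoxy-2-{[1-(4-methoxyphenyl)ethenyl]oxy}-6-[(3-methylbut-2-en-1-yl)oxy]benzaldehyde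
Conditions: PPTS (5 mol %), acetone/H2O 20:1, 0 °C; NaHCO3 quench
Reagents that add atoms: water, O
Why: in this acetal hydrolysis the benzylic oxocarbenium ion is stabilised by three ring oxygens and should form far faster than the aryl enol ether is protonated at carbon, so the aldehyde is released with the enol ether intact.

Step 6
Reactants: 8 4-methoxy-2-{[1-(4-methoxyphenyl)ethenyl]oxy}-6-[(3-methylbut-2-en-1-yl)oxy]benzaldehyde
Product: 9 (2S)-7-methoxy-2-(4-methoxyphenyl)-5-[(3-methylbut-2-en-1-yl)oxy]-2,3-dihydro-4H-chromen-4-one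
Conditions: [Rh(cod)Cl]2 (2.5 mol %), DTBM-SEGPHOS (5 mol %; enantiomer chosen for the (2S) product), NaB[3,5-(CF3)2C6H3]4 (5 mol %), 4 Å sieves, 1,4-dioxane, 80 °C
Reagents that add atoms: none
Why: Proposed new method: cationic monovalent rhodium, held by the enol ether π-bond, should insert into the neighbouring formyl C–H to give an acyl hydride of trivalent rhodium, the 1,1-disubstituted alkene then inserts into Rh–H with H going to C2 and rhodium to the terminal C3, and C–C reductive elimination from the seven-membered acyl–alkyl rhodacycle forms C3–C4. The closest known reaction type is the rhodium-catalysed enantioselective intramolecular hydroacylation of aryl aldehydes bearing an ortho-tethered 1,1-disubstituted alkene (ortho-allylbenzaldehydes to 3-substituted tetralones, N-(1-arylvinyl)indole-2-carbaldehydes to fused ketones), which has not been shown for aryl 1-arylvinyl ethers. Ring C closes in a formal 6-endo-trig mode with respect to C2=C3. The C2 stereocentre is created by hydride transfer to one face of the prochiral alkene and is controlled by the C2-symmetric bisphosphine on rhodium. The step needs C3–C4 rather than C2–C4 bond formation (the latter would give a 2-aryl-2-methylbenzofuran-3-one), which is secured because that path requires a tertiary alkyl–rhodium and reductive elimination to a quaternary carbon. It also needs the enol ether to react before the prenyl alkene and before decarbonylation, which the slow insertion of trisubstituted alkenes and the chelating alkene and O1 should secure.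

Step 7
Reactants: 9 (2S)-7-methoxy-2-(4-methoxyphenyl)-5-[(3-methylbut-2-en-1-yl)oxy]-2,3-dihydro-4H-chromen-4-one
Product: 12 flowerine, via ortho-dienone 10 (not isolated), via para-dienone 11 (not isolated)
Conditions: Eu(fod)3 (10 mol %), acid-free CHCl3, 65 °C, sealed tube
Reagents that add atoms: none
Why: the europium-catalysed para-Claisen–Cope rearrangement known for 5-O-prenyl flavonoids ([3,3] shift to C6, [3,3] shift on to C8, then enolisation to the hydrogen-bonded 5-hydroxyl) should move the prenyl group to C8, and the neutral aprotic medium should leave C2 untouched.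

## Compound list

1 | 2,6-dihydroxy-4-methoxybenzaldehyde | COc1cc(O)c(C=O)c(O)c1 | starting material
2 | prenyl bromide (1-bromo-3-methylbut-2-ene) | CC(C)=CCBr | starting material
3 | 2-hydroxy-4-methoxy-6-[(3-methylbut-2-en-1-yl)oxy]benzaldehyde | COc1cc(O)c(C=O)c(OCC=C(C)C)c1 | intermediate
4 | 4-methoxybenzoyl chloride | COc1ccc(C(=O)Cl)cc1 | starting material
5 | 2-formyl-5-methoxy-3-[(3-methylbut-2-en-1-yl)oxy]phenyl 4-methoxybenzoate | COc1ccc(C(=O)Oc2cc(OC)cc(OCC=C(C)C)c2C=O)cc1 | intermediate
6 | 2-(dimethoxymethyl)-5-methoxy-3-[(3-methylbut-2-en-1-yl)oxy]phenyl 4-methoxybenzoate | COc1ccc(C(=O)Oc2cc(OC)cc(OCC=C(C)C)c2C(OC)OC)cc1 | intermediate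
7 | 2-(dimethoxymethyl)-5-methoxy-1-{[1-(4-methoxyphenyl)ethenyl]oxy}-3-[(3-methylbut-2-en-1-yl)oxy]benzene | COc1ccc(C(=C)Oc2cc(OC)cc(OCC=C(C)C)c2C(OC)OC)cc1 | intermediate
8 | 4-methoxy-2-{[1-(4-methoxyphenyl)ethenyl]oxy}-6-[(3-methylbut-2-en-1-yl)oxy]benzaldehyde | COc1ccc(C(=C)Oc2cc(OC)cc(OCC=C(C)C)c2C=O)cc1 | intermediate
9 | (2S)-7-methoxy-2-(4-methoxyphenyl)-5-[(3-methylbut-2-en-1-yl)oxy]-2,3-dihydro-4H-chromen-4-one | COc1ccc([C@@H]2CC(=O)c3c(OCC=C(C)C)cc(OC)cc3O2)cc1 | intermediate
10 | (2S)-7-methoxy-2-(4-methoxyphenyl)-6-(2-methylbut-3-en-2-yl)-2,3-dihydro-4H-chromene-4,5(6H)-dione (ortho-dienone, both C6 epimers, not isolated) | COc1ccc([C@@H]2CC(=O)C3=C(O2)C=C(OC)C(C(C)(C)C=C)C3=O)cc1 | intermediate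
11 | (2S)-7-methoxy-2-(4-methoxyphenyl)-8-(3-methylbut-2-en-1-yl)-2,3-dihydro-4H-chromene-4,5(8H)-dione (para-dienone, both C8 epimers, not isolated) | COc1ccc([C@@H]2CC(=O)C3=C(O2)C(CC=C(C)C)C(OC)=CC3=O)cc1 | intermediate
12 | flowerine, (2S)-5-hydroxy-7-methoxy-2-(4-methoxyphenyl)-8-(3-methylbut-2-en-1-yl)-2,3-dihydro-4H-chromen-4-one | COc1ccc([C@@H]2CC(=O)c3c(O)cc(OC)c(CC=C(C)C)c3O2)cc1 | target

## Summary

Total step count: 7. Longest linear sequence: 7 steps (1 to 12).

## Steps most likely to fail

**Step 6 (proposed new method).** The acyl rhodium hydride may decarbonylate, the alkyl–rhodium may eliminate β-aryloxide, closure may occur at C2 to give the five-membered ring, the prenyl alkene may insert, or facial discrimination may be poor. The fallback uses known chemistry, sets out from 3 and comes back at 9, making the C2–aryl bond instead of C3–C4.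
- Aldehyde 3 is treated with HC≡CMgBr (excess, THF, 0 °C) to give the propargylic alcohol 1-{2-hydroxy-4-methoxy-6-[(3-methylbut-2-en-1-yl)oxy]phenyl}prop-2-yn-1-ol F1.
- MnO2 in CH2Cl2 oxidises it to the ynone 1-{2-hydroxy-4-methoxy-6-[(3-methylbut-2-en-1-yl)oxy]phenyl}prop-2-yn-1-one F2.
- K2CO3 in acetone closes this by 6-endo-dig oxa-Michael addition to the chromone 7-methoxy-5-[(3-methylbut-2-en-1-yl)oxy]-4H-chromen-4-one F3.
- Enantioselective conjugate addition of 4-methoxyphenylboronic acid, catalysed by divalent palladium with a pyridine–oxazoline ligand (Pd(OCOCF3)2, (R)-t-BuPyOX or its antipode, NH4PF6, H2O, 1,2-dichloroethane, 60 °C), a known route from chromones to flavanones, should then give 9.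

**Step 7.** The ortho-dienone may enolise before the Cope shift, leaving a reversed prenyl group at C6, and the C2 configuration may erode by reversible opening of ring C (retro-oxa-Michael) under Lewis acid and heat. The fallback moves the prenyl group before any stereocentre exists; it sets out from 5 and comes back at 12.
- The same Eu(fod)3-catalysed para-Claisen–Cope rearrangement on 5 should give 2-formyl-3-hydroxy-5-methoxy-6-(3-methylbut-2-en-1-yl)phenyl 4-methoxybenzoate F4, with the prenyl group next to the ester oxygen.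
- MOMCl and i-Pr2NEt give the MOM ether 2-formyl-5-methoxy-3-(methoxymethoxy)-6-(3-methylbut-2-en-1-yl)phenyl 4-methoxybenzoate F5.
- HC(OMe)3 with catalytic camphorsulfonic acid gives the dimethyl acetal 2-(dimethoxymethyl)-5-methoxy-3-(methoxymethoxy)-6-(3-methylbut-2-en-1-yl)phenyl 4-methoxybenzoate F6.
- Cp2TiMe2 gives the enol ether 2-(dimethoxymethyl)-5-methoxy-1-(methoxymethoxy)-3-{[1-(4-methoxyphenyl)ethenyl]oxy}-4-(3-methylbut-2-en-1-yl)benzene F7.
- PPTS in wet acetone releases the aldehyde 4-methoxy-6-(methoxymethoxy)-2-{[1-(4-methoxyphenyl)ethenyl]oxy}-3-(3-methylbut-2-en-1-yl)benzaldehyde F8.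
- The hydroacylation of step 6 should give (2S)-7-methoxy-5-(methoxymethoxy)-2-(4-methoxyphenyl)-8-(3-methylbut-2-en-1-yl)-2,3-dihydro-4H-chromen-4-one F9.
- Dilute HCl in MeOH at rt removes the MOM group to give 12.

**Step 5.** Protonation at carbon and hydrolysis of the enol ether may compete with ionisation of the acetal, so that the vinyl ether is lost during unmasking or on SiO2. The fallback never masks the aldehyde; it sets out from 3 and comes back at 8.
- Mitsunobu etherification of 3 with racemic 2-bromo-1-(4-methoxyphenyl)ethanol (PPh3, DIAD, THF, 0 °C to rt) should give the bromo ether 2-{[2-bromo-1-(4-methoxyphenyl)ethyl]oxy}-4-methoxy-6-[(3-methylbut-2-en-1-yl)oxy]benzaldehyde F10.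
- Classical dehydrobromination with KOtBu in THF at 0 °C removes the benzylic α-oxy hydrogen and bromide to give the enol ether 8.

## Further compounds

F1 | step 6 | 1-{2-hydroxy-4-methoxy-6-[(3-methylbut-2-en-1-yl)oxy]phenyl}prop-2-yn-1-ol (racemic) | COc1cc(O)c(C(O)C#C)c(OCC=C(C)C)c1
F2 | step 6 | 1-{2-hydroxy-4-methoxy-6-[(3-methylbut-2-en-1-yl)oxy]phenyl}prop-2-yn-1-one | COc1cc(O)c(C(=O)C#C)c(OCC=C(C)C)c1
F3 | step 6 | 7-methoxy-5-[(3-methylbut-2-en-1-yl)oxy]-4H-chromen-4-one | COc1cc(OCC=C(C)C)c2c(c1)OC=CC2=O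
F4 | step 7 | 2-formyl-3-hydroxy-5-methoxy-6-(3-methylbut-2-en-1-yl)phenyl 4-methoxybenzoate | COc1ccc(C(=O)Oc2c(CC=C(C)C)c(OC)cc(O)c2C=O)cc1
F5 | step 7 | 2-formyl-5-methoxy-3-(methoxymethoxy)-6-(3-methylbut-2-en-1-yl)phenyl 4-methoxybenzoate | COc1ccc(C(=O)Oc2c(CC=C(C)C)c(OC)cc(OCOC)c2C=O)cc1
F6 | step 7 | 2-(dimethoxymethyl)-5-methoxy-3-(methoxymethoxy)-6-(3-methylbut-2-en-1-yl)phenyl 4-methoxybenzoate | COc1ccc(C(=O)Oc2c(CC=C(C)C)c(OC)cc(OCOC)c2C(OC)OC)cc1
F7 | step 7 | 2-(dimethoxymethyl)-5-methoxy-1-(methoxymethoxy)-3-{[1-(4-methoxyphenyl)ethenyl]oxy}-4-(3-methylbut-2-en-1-yl)benzene | COc1ccc(C(=C)Oc2c(CC=C(C)C)c(OC)cc(OCOC)c2C(OC)OC)cc1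
F8 | step 7 | 4-methoxy-6-(methoxymethoxy)-2-{[1-(4-methoxyphenyl)ethenyl]oxy}-3-(3-methylbut-2-en-1-yl)benzaldehyde | COc1ccc(C(=C)Oc2c(CC=C(C)C)c(OC)cc(OCOC)c2C=O)cc1
F9 | step 7 | (2S)-7-methoxy-5-(methoxymethoxy)-2-(4-methoxyphenyl)-8-(3-methylbut-2-en-1-yl)-2,3-dihydro-4H-chromen-4-one | COc1ccc([C@@H]2CC(=O)c3c(OCOC)cc(OC)c(CC=C(C)C)c3O2)cc1
F10 | step 5 | 2-{[2-bromo-1-(4-methoxyphenyl)ethyl]oxy}-4-methoxy-6-[(3-methylbut-2-en-1-yl)oxy]benzaldehyde (racemic) | COc1ccc(C(CBr)Oc2cc(OC)cc(OCC=C(C)C)c2C=O)cc1
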